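## Structural features

Skeleton numbering used throughout: spiro atom C5; cyclohexene C10(C14)=C1–C2–C3–C4(C15)–C5; cyclopentane C5–C6–C7–C8–C9; lactone C7–C11(=C13H2)–C12(=O)–O–C8. TBS = tert-butyldimethylsilyl, PMB = 4-methoxybenzyl.

The target is a spiro[4.5]decane sesquiterpenoid in which a cyclohexene and a cyclopentane share only the quaternary carbon C5. A cis-fused α-methylene-γ-butyrolactone is annulated on C7/C8 of the five-membered ring, and C10 carries the C14 methylene whose oxygen is acylated by angelic acid. Four of the six stereocentres are contiguous on the six-membered ring: C2 (S), C3 (S), C4 (R) and C5 (R), with O2 trans to O3, O3 trans to the C15 methyl, C9 trans and C6 cis to C15. C7 (R) and C8 (R) are cis to each other, and the lactone lies on the cyclopentane face turned towards C10. The α-methylene lactone is a Michael acceptor, the angelate isomerises easily from Z to E (tiglate), and the C2 carbinol and C14 ester are allylic and can ionise. The real difficulty is twofold: the all-carbon spiro centre next to C4, and the relay of configuration from C5 to C7/C8, because the two cyclopentane faces differ only by C14 on C10 and C15 on C4, both gauche to C6. The key step uses the fact that C5 carries two ring methylenes (C6 and C9) and is α to C10. With C10 as a ketone, C5=C6 becomes an exocyclic enone that can take up C7–C8–C9 as one three-carbon unit, and the adjacent C4 methyl decides the face at C5.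

## Logic of the disconnections

38 ⇒ 37. The O–Si bonds at O2 and O3 are cut last. The diol must stay masked while C14 is acylated, and the demand is a desilylation that leaves the angelate, the allylic system and the methylene lactone alone.

37 ⇒ 34 + 35. The acyl C–O bond at O14 is cut. The angeloyl group is the most isomerisation-prone part, so it enters after all enolate chemistry. This removes five carbons and leads to commercial 35. The forward acylation must not pass through intermediates that allow Z to E isomerisation.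

34 ⇒ 33 ⇒ 30. The benzylic O–C bond of the C14 ether and then the C11=C13 bond are cut. The Michael acceptor is created only after the last hydride and alkylation steps. The forward step needs the lactone to be the only enolisable site.

30 ⇒ 28. The O8–C12 acyl bond and the C8–H bond are cut. The lactone becomes a γ-keto ester and C8 is derived from C7. The demand is hydride attack anti to the C7 side chain so that the hydroxy ester is cis and can close.

28 ⇒ 25 + 26, and 25 ⇒ 24. The C7–C11 bond is cut. Since C14 and C15 shield opposite faces of the cyclopentane to a similar degree, the face at C7 is assigned to a chiral hydrazone auxiliary and not to the substrate. The forward step needs deprotonation at C7 and not at the neopentyl C9, and auxiliary removal without epimerisation.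

24 ⇒ 22. The C8=O bond is traced back to the C8 exocyclic methylene, which serves as a masked ketone through all organolithium, enolate and hydride steps on the six-membered ring. The demand is cleavage of the 1,1-disubstituted alkene in the presence of C10=C1.

22 ⇒ 21 ⇒ 20 ⇒ 19. The two O–Si bonds, the C2–H bond and the C3–O bond are cut. This reduces the trans-diol to a plain enone. Forward, the oxidant must enter C3 anti to C15 and the hydride must reach C2 from the O3 face.

19 ⇒ 14 + 17. The C10–C14 bond is cut with a 1,3-carbonyl transposition. The vinylogous ester of 14 is at once the activating group of the key step and the latent C10=C1–C2=O enone. The demand is 1,2-addition to a carbonyl flanked by the quaternary C5.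

17 ⇒ 15 + 16. The ether C–O bond of the hydroxymethyl-anion equivalent is cut, which gives two commercial pieces.

14 ⇒ 12 + 13. The C6–C7 and C5–C9 bonds are cut, which removes the whole cyclopentane and the spiro centre in one operation. The forward step needs an acceptor that reacts only at the exocyclic alkene and an enolate that closes anti to C15.

12 ⇒ 9. The C5=C6 bond is cut. The exocyclic methylene comes from a one-carbon iminium electrophile, and the enolate must be formed at C5 (α′) and not at C3 (γ).

9 ⇒ 8 ⇒ 5. The C2–O bond and then the C2–S bond are cut. The β-heteroatom is put on an existing enone so that the C10 carbonyl never changes place and the ring never becomes the achiral 1,3-dione. Forward, the exchange of sulfur for ethoxy must run under base only.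

5 ⇒ 1 + 2. The C4–C5 bond (Michael) and the C1=C2 bond (aldol condensation) are cut. The C4 stereocentre is set by an amine catalyst on two commodity chemicals, and the demand is high face selectivity at the β-carbon of 1.

## Other disconnections considered

Alternative 1: The cut is C7–C11 of the lactone, made together with a sacrificial C6–C11 bond.
- Forward step: diazoacetate A2 (a C8 ester on a spirocycle with a C6=C7 alkene) is decomposed by Rh2(OAc)4. The carbenoid cyclopropanates C6=C7 to give the cyclopropane-fused lactone A1, and the C6–C11 bond is then cleaved reductively.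
- In favour: C11 is delivered from the C8 oxygen, so cis fusion is enforced and C7 follows from C8 without an auxiliary. On this point the alternative is better than the chosen plan, which spends steps 12 and 13 on C7.
- Against: the step does not build the spiro centre, so a spiroannulation is still needed first. The C8 carbinol must be set relative to C5, which is the same remote problem (the two plans are equal there). Ring opening has to choose C6–C11 over C7–C11. A1 still has C14 as a methyl and C2 as a methylene, so two allylic oxidations would follow in the presence of the lactone.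
- Comparison: the carbenoid addition is concerted and stereospecific, whereas the chosen plan uses a stepwise ionic annulation. In step count the alternative is longer (allylic alcohol, diazo ester, cyclopropanation, opening, methylenation, then oxidation at C14 and C2).

Alternative 2: The cut is C5–C10.
- Forward step: the (Z)-alkenyl iodide A4 is turned into an alkenylpalladium (Pd(OAc)2, formate) or an alkenyl radical (Bu3SnH) that closes 6-exo onto the β-carbon of the cyclopentenone. This gives the spiro ketone A3.
- Equal point: A3 is identical in constitution and configuration with 24, so from there on both plans share the same end game.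
- In favour: the C2–C4 triad is assembled in open-chain form with the diol protected from the start. No carbonyl transposition and no sensitive cross-conjugated methylene ketone such as 12 are needed; this is better than the chosen plan. After insertion the alkylpalladium has no β-hydrogen on the new quaternary carbon, so hydride capture should be clean.
- Against: bond formation at a fully substituted β-carbon is slow and competes with simple reduction of the alkenyl species or 1,5-hydrogen transfer. The C5 configuration depends on which cyclopentenone face is presented, and those faces differ only by CH2 versus CH=. Induction from C4 is therefore less secure than the enolate allylation anti to the methyl in the chosen plan.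
- Step economy: A4 needs roughly eight to ten steps, so A3 is not reached sooner than 24 (steps 1–11).

Alternative 3: The cut is C5–C6, formed while C6–C10 is broken.
- Forward step: irradiation of the cross-conjugated hexahydronaphthalenone A6 in aqueous acetic acid gives the spiro enone A5, through a cyclopropyl oxyallyl cation and water capture at C10.
- In favour: the spiro centre is transferred stereospecifically from the angular carbon of a decalin, which is equal to or better than the chosen plan at C5. C11 and C12 are already attached to C7 as an acetic ester, which is better because no C7 alkylation is needed.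
- Against: A5 has a tertiary C10 carbinol with C14 as a methyl and no oxygen at C2. A regioselective dehydration to C10=C1 and allylic oxidations at C14 and C2 (the latter with stereocontrol) must follow. The C6=C7 enone still has to be reduced with control of C7/C8 relative to C5 (equal to the chosen plan). The spiro and the hydroazulenone rearrangement modes compete, and dilute irradiation limits scale.
- Comparison: the photochemical skeletal change is shorter to the spirocycle, but more redox adjustments remain afterwards than in the chosen plan.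

Key step: step 5

Remark on the chemistry: 5-methylcyclohexane-1,3-dione has a mirror plane through C2 and C5 and cannot be resolved, and its mono enol ethers racemise by acid-catalysed 1,3-transposition of the alkoxy group; C4 is therefore set by an enantioselective Michael addition and the enol ether is installed under base on a ring whose carbonyl never moves.

## Route

Step 1
Reactants: 1 (E)-but-2-enal; 2 tert-butyl 3-oxobutanoate
Product: 5 (5S)-5-methylcyclohex-2-en-1-one, via Michael adduct 3 (not isolated), via cyclohexenone ester 4 (not isolated)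
Conditions: (R)-2-{bis[3,5-bis(trifluoromethyl)phenyl][(trimethylsilyl)oxy]methyl}pyrrolidine (10 mol%), neat, rt; then p-TsOH·H2O (20 mol%), PhMe, 80 °C
Reagents that add atoms: none
Why: Iminium-ion organocatalysis (asymmetric Michael addition): the keto ester adds to the β-carbon of the (E)-iminium ion on the face anti to the diaryl(silyloxy)methyl group, which with the (R)-catalyst should give the (S)-configured methyl carbon (C4 of the target); acid then drives the intramolecular aldol condensation, tert-butyl ester cleavage and decarboxylation.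

Step 2
Reactants: 5 (5S)-5-methylcyclohex-2-en-1-one
Product: 8 (5R)-5-methyl-3-(phenylsulfanyl)cyclohex-2-en-1-one, via thiol adduct 6 (not isolated), via chloro sulfide 7 (not isolated)
Conditions: PhSH, Et3N (cat.), CH2Cl2, 0 °C to rt; then N-chlorosuccinimide, 0 °C; then Et3N (1.2 equiv), rt
Reagents that add atoms: benzenethiol, Sc1ccccc1
Why: Thia-Michael addition, then α-chlorination of the sulfide and dehydrochlorination to the conjugated vinylogous thioester; the carbonyl stays on its carbon, so no symmetric intermediate arises and the methyl stereocentre is untouched (its descriptor becomes R only because sulfur raises the priority of one branch).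

Step 3
Reactants: 8 (5R)-5-methyl-3-(phenylsulfanyl)cyclohex-2-en-1-one
Product: 9 (5S)-3-ethoxy-5-methylcyclohex-2-en-1-one
Conditions: NaOEt, EtOH, 0 °C to rt; AcOH quench
Reagents that add atoms: sodium ethoxide, CC[O-].[Na+]
Why: Addition–elimination at the β-carbon: ethoxide adds and the thiolate, the better leaving group, is expelled; under basic conditions the carbonyl oxygen cannot change place, so the enol ether should keep its configuration.

Step 4
Reactants: 9 (5S)-3-ethoxy-5-methylcyclohex-2-en-1-one
Product: 12 (5S)-3-ethoxy-5-methyl-6-methylidenecyclohex-2-en-1-one, via Mannich base 10 (not isolated), via ammonium iodide 11 (not isolated)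
Conditions: LiN(i-Pr)2, THF, −78 °C; CH2=NMe2+ I−, −78 °C to rt; then MeI, rt; then aq. NaHCO3, rt; used at once
Reagents that add atoms: dimethylmethyleneiminium iodide, C=[N+](C)C.[I-]
Why: Kinetic α′-deprotonation of the vinylogous ester, Mannich reaction with Eschenmoser's salt, exhaustive methylation and E1cB loss of trimethylamine; no new stereocentre survives, and the cross-conjugated methylene ketone is used fresh because it can dimerise or isomerise towards a phenol.

Step 5
Reactants: 12 (5S)-3-ethoxy-5-methyl-6-methylidenecyclohex-2-en-1-one; 13 2-[(trimethylsilyl)methyl]prop-2-en-1-yl acetate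
Product: 14 (5R,10S)-8-ethoxy-10-methyl-2-methylidenespiro[4.5]dec-7-en-6-one
Conditions: Pd(OAc)2 (5 mol%), P(O-i-Pr)3 (30 mol%), 13 (1.5 equiv), THF, 65 °C
Reagents that add atoms: none
Why: Zerovalent palladium, formed from Pd(OAc)2 (divalent palladium) and the phosphite, ionises the allyl acetate 13, and the acetate set free removes the silyl group to leave the palladium-bound trimethylenemethane zwitterion. Its carbanionic terminus adds in Michael fashion to the exocyclic C6 of 12 (C6–C7), and the C5/C10 enolate so formed attacks a terminus of the cationic π-allyl unit (C5–C9). The closest known reaction type is the palladium–trimethylenemethane (3+2) cycloaddition to α-methylene ketones, which gives spiro methylenecyclopentanes. The cyclopentane is closed by a 5-exo C-allylation of the enolate, the palladium leaving group lying outside the new ring. The only new stereocentre, C5, is controlled by the C4 methyl: in the enolate C15 is pseudoaxial to avoid A(1,2) strain with the C6 side chain, so C9 bonds to the opposite face and ends trans to C15 with C6 cis. Site selectivity is needed between the exocyclic and the ring alkene; the β-ethoxy group deactivates C1=C2 as a vinylogous ester, and the s-cis methylene ketone suits the stepwise mechanism. The neutral conditions leave C4 and the enol ether in place, and the methylene left on C8 marks the future lactone oxygen.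

Step 6
Reactants: 15 tributyl(iodomethyl)stannane; 16 (4-methoxyphenyl)methanol
Product: 17 tributyl{[(4-methoxyphenyl)methoxy]methyl}stannane
Conditions: NaH, THF/DMF, 0 °C to rt
Reagents that add atoms: none
Why: Williamson ether synthesis; the alkoxide displaces iodide from the primary α-stannyl carbon by SN2.

Step 7
Reactants: 14 (5R,10S)-8-ethoxy-10-methyl-2-methylidenespiro[4.5]dec-7-en-6-one; 17 tributyl{[(4-methoxyphenyl)methoxy]methyl}stannane
Product: 19 (5R,10S)-10-methyl-2-methylidene-6-[(PMB-oxy)methyl]spiro[4.5]dec-6-en-8-one, via tertiary carbinol 18 (not isolated)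
Conditions: 17, n-BuLi, THF, −78 °C; then 14, −78 to 0 °C; then 1 M HCl, THF, 0 °C to rt
Reagents that add atoms: water, O
Why: Tin–lithium exchange gives the α-alkoxy organolithium, which adds 1,2 to the vinylogous ester carbonyl C10; acid then effects the Stork–Danheiser transposition (ionisation of the carbinol, hydrolysis of the enol ether), placing the ketone at C2 and C14 on C10=C1, while the C8 methylene is inert and masks the C8 ketone.

Step 8
Reactants: 19 (5R,10S)-10-methyl-2-methylidene-6-[(PMB-oxy)methyl]spiro[4.5]dec-6-en-8-one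
Product: 20 (5R,9S,10R)-9-hydroxy-10-methyl-2-methylidene-6-[(PMB-oxy)methyl]spiro[4.5]dec-6-en-8-one
Conditions: LiN(i-Pr)2, THF, −78 °C; 3-phenyl-2-(phenylsulfonyl)oxaziridine, −78 °C; aq. NH4Cl
Reagents that add atoms: 3-phenyl-2-(phenylsulfonyl)oxaziridine, O=S(=O)(c1ccccc1)N1OC1c1ccccc1
Why: Kinetic α′-enolisation of the enone at C3 and electrophilic hydroxylation (Davis oxidation); the enolate face that carries C15 on C4 and C6 on C5 is the more crowded, so oxygen should enter from the other face and O3 comes out trans to the C4 methyl.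

Step 9
Reactants: 20 (5R,9S,10R)-9-hydroxy-10-methyl-2-methylidene-6-[(PMB-oxy)methyl]spiro[4.5]dec-6-en-8-one
Product: 21 (5R,8S,9S,10R)-10-methyl-2-methylidene-6-[(PMB-oxy)methyl]spiro[4.5]dec-6-ene-8,9-diol
Conditions: Me4NBH(OAc)3, MeCN/AcOH (1:1), −30 to 0 °C
Reagents that add atoms: none
Why: Hydroxyl-directed reduction (Evans–Saksena type): boron binds to O3 by ligand exchange and delivers hydride to C2 on the O3 face, so O2 should be trans to O3; the acetoxyborohydride leaves the alkenes alone.

Step 10
Reactants: 21 (5R,8S,9S,10R)-10-methyl-2-methylidene-6-[(PMB-oxy)methyl]spiro[4.5]dec-6-ene-8,9-diol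
Product: 22 (5R,8S,9S,10R)-8,9-bis(TBS-oxy)-10-methyl-2-methylidene-6-[(PMB-oxy)methyl]spiro[4.5]dec-6-ene
Conditions: t-BuMe2SiOTf, 2,6-lutidine, CH2Cl2, 0 °C to rt
Reagents that add atoms: tert-butyldimethylsilyl trifluoromethanesulfonate, CC(C)(C)[Si](C)(C)OS(=O)(=O)C(F)(F)F
Why: Silylation of both secondary hydroxyls with a silyl triflate reactive enough for the hindered O3; the ethers tolerate amide bases, hydride and DDQ and are removable with fluoride at the end.

Step 11
Reactants: 22 (5R,8S,9S,10R)-8,9-bis(TBS-oxy)-10-methyl-2-methylidene-6-[(PMB-oxy)methyl]spiro[4.5]dec-6-ene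
Product: 24 (5R,8S,9S,10R)-8,9-bis(TBS-oxy)-10-methyl-6-[(PMB-oxy)methyl]spiro[4.5]dec-6-en-2-one, via diol 23 (not isolated)
Conditions: OsO4 (2 mol%), NaIO4, 2,6-lutidine, 1,4-dioxane/H2O (3:1), rt
Reagents that add atoms: osmium tetroxide, O=[Os](=O)(=O)=O; sodium periodate, [Na+].[O-]I(=O)(=O)=O
Why: Lemieux–Johnson oxidation: the open 1,1-disubstituted alkene should be dihydroxylated far faster than C10=C1, which is trisubstituted, flanked by the quaternary C5 and deactivated by two allylic C–O bonds; periodate cleaves the diol to the C8 ketone.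

Step 12
Reactants: 24 (5R,8S,9S,10R)-8,9-bis(TBS-oxy)-10-methyl-6-[(PMB-oxy)methyl]spiro[4.5]dec-6-en-2-one
Product: 25 (2R)-N-[(5R,8S,9S,10R)-8,9-bis(TBS-oxy)-10-methyl-6-[(PMB-oxy)methyl]spiro[4.5]dec-6-en-2-ylidene]-2-(methoxymethyl)pyrrolidin-1-amine
Conditions: (2R)-2-(methoxymethyl)pyrrolidin-1-amine (RAMP), 4 Å molecular sieves, PhMe, 60 °C
Reagents that add atoms: (2R)-2-(methoxymethyl)pyrrolidin-1-amine, COC[C@H]1CCCN1N
Why: Hydrazone condensation at the only ketone; the auxiliary is installed because the cyclopentane faces at C7 are shielded about equally by C14 and C15, so reagent control is the safer way to set C7.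

Step 13
Reactants: 25 RAMP hydrazone of 24; 26 tert-butyl 2-bromoacetate
Product: 28 tert-butyl 2-[(2R,5R,8S,9S,10R)-8,9-bis(TBS-oxy)-10-methyl-3-oxo-6-[(PMB-oxy)methyl]spiro[4.5]dec-6-en-2-yl]acetate, via alkylated hydrazone 27 (not isolated)
Conditions: LiN(i-Pr)2, THF, 0 °C; then 26, −100 °C to rt; then sat. aq. (CO2H)2, Et2O, rt
Reagents that add atoms: water, O
Why: SAMP/RAMP hydrazone alkylation: deprotonation should occur at C7 because C9 is neopentyl, and the chelated azaenolate is alkylated on the face fixed by the auxiliary; SAMP is known to give the opposite sense for this substitution pattern (as in (S)-4-methylheptan-3-one), so RAMP should give 7R, and two-phase oxalic acid hydrolysis frees the ketone without epimerising C7.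

Step 14
Reactants: 28 tert-butyl 2-[(2R,5R,8S,9S,10R)-8,9-bis(TBS-oxy)-10-methyl-3-oxo-6-[(PMB-oxy)methyl]spiro[4.5]dec-6-en-2-yl]acetate
Product: 30 (1R,3a'R,4S,5S,6R,6a'R)-4,5-bis(TBS-oxy)-6-methyl-2-[(PMB-oxy)methyl]-3a',4',6',6a'-tetrahydrospiro[cyclohex-2-ene-1,5'-cyclopenta[b]furan]-2'(3'H)-one, via hydroxy ester 29 (not isolated)
Conditions: LiBH(s-Bu)3, THF, −78 °C to rt; aq. NH4Cl
Reagents that add atoms: none
Why: The bulky hydride attacks C8 anti to the C7 side chain and gives the cis alkoxide, which closes the γ-lactone by 5-exo-trig acyl substitution with loss of tert-butoxide; only the cis-fused bicycle can form, so C8 follows from C7.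

Step 15
Reactants: 30 cis-fused lactone (PMB ether, bis-TBS ether)
Product: 33 (1R,3a'R,4S,5S,6R,6a'R)-4,5-bis(TBS-oxy)-6-methyl-3'-methylidene-2-[(PMB-oxy)methyl]-3a',4',6',6a'-tetrahydrospiro[cyclohex-2-ene-1,5'-cyclopenta[b]furan]-2'(3'H)-one, via Mannich base 31 (not isolated), via ammonium iodide 32 (not isolated)
Conditions: LiN(i-Pr)2, THF, −78 °C; CH2=NMe2+ I−, −78 °C to rt; then MeI, rt; then aq. NaHCO3, EtOAc, rt
Reagents that add atoms: dimethylmethyleneiminium iodide, C=[N+](C)C.[I-]
Why: Mannich reaction of the lactone enolate (the only enolisable position), quaternisation and E1cB elimination give the α-methylene lactone; the transient C11 stereocentre is lost.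

Step 16
Reactants: 33 α-methylene lactone (PMB ether, bis-TBS ether)
Product: 34 (1R,3a'R,4S,5S,6R,6a'R)-4,5-bis(TBS-oxy)-2-(hydroxymethyl)-6-methyl-3'-methylidene-3a',4',6',6a'-tetrahydrospiro[cyclohex-2-ene-1,5'-cyclopenta[b]furan]-2'(3'H)-one
Conditions: DDQ, CH2Cl2/pH 7 buffer (10:1), 0 °C
Reagents that add atoms: none
Why: Oxidative cleavage of the 4-methoxybenzyl ether through benzylic hydride abstraction and hydrolysis of the oxocarbenium ion; silyl ethers and the methylene lactone are inert to the quinone.

Step 17
Reactants: 34 C14 allylic alcohol (bis-TBS ether); 35 (Z)-2-methylbut-2-enoic acid (angelic acid)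
Product: 37 [(1R,3a'R,4S,5S,6R,6a'R)-4,5-bis(TBS-oxy)-6-methyl-3'-methylidene-2'-oxo-3',3a',4',6a'-tetrahydro-2'H,6'H-spiro[cyclohex-2-ene-1,5'-cyclopenta[b]furan]-2-yl]methyl (2Z)-2-methylbut-2-enoate, via mixed anhydride 36 (not isolated)
Conditions: 35, 2,4,6-Cl3C6H2COCl, Et3N, PhMe, rt; then 34, 60 °C
Reagents that add atoms: none
Why: Yamaguchi-type esterification without a nucleophilic catalyst: the primary alcohol attacks the less hindered angeloyl carbonyl of the mixed anhydride, and leaving out 4-(dimethylamino)pyridine avoids the addition–elimination path that turns angelates into tiglates.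

Step 18
Reactants: 37 bis-TBS ether of the target
Product: 38 [(1R,3a'R,4S,5S,6R,6a'R)-4,5-dihydroxy-6-methyl-3'-methylidene-2'-oxo-3',3a',4',6a'-tetrahydro-2'H,6'H-spiro[cyclohex-2-ene-1,5'-cyclopenta[b]furan]-2-yl]methyl (2Z)-2-methylbut-2-enoate
Conditions: HF·pyridine, pyridine, THF, 0 °C to rt
Reagents that add atoms: none
Why: Fluoride-mediated cleavage of both silyl ethers under buffered, weakly acidic conditions that should not isomerise the angelate or add to the methylene lactone.

## Compound list

1 | (E)-but-2-enal | C/C=C/C=O | starting material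
2 | tert-butyl 3-oxobutanoate | CC(=O)CC(=O)OC(C)(C)C | starting material
3 | tert-butyl (3S)-2-acetyl-3-methyl-5-oxopentanoate (C2 epimers) | CC(=O)C(C(=O)OC(C)(C)C)[C@@H](C)CC=O | intermediate
4 | tert-butyl (6S)-6-methyl-2-oxocyclohex-3-ene-1-carboxylate (C1 epimers) | O=C1C=CC[C@H](C)C1C(=O)OC(C)(C)C | intermediate
5 | (5S)-5-methylcyclohex-2-en-1-one | O=C1C=CC[C@H](C)C1 | intermediate
6 | (3R)-3-methyl-5-(phenylsulfanyl)cyclohexan-1-one (C5 epimers) | O=C1CC(Sc2ccccc2)C[C@H](C)C1 | intermediate
7 | (5R)-3-chloro-5-methyl-3-(phenylsulfanyl)cyclohexan-1-one (C3 epimers) | O=C1CC(Cl)(Sc2ccccc2)C[C@H](C)C1 | intermediate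
8 | (5R)-5-methyl-3-(phenylsulfanyl)cyclohex-2-en-1-one | O=C1C=C(Sc2ccccc2)C[C@H](C)C1 | intermediate
9 | (5S)-3-ethoxy-5-methylcyclohex-2-en-1-one | O=C1C=C(OCC)C[C@H](C)C1 | intermediate
10 | (5S)-6-[(dimethylamino)methyl]-3-ethoxy-5-methylcyclohex-2-en-1-one (C6 epimers) | O=C1C=C(OCC)C[C@H](C)C1CN(C)C | intermediate
11 | {[(6S)-4-ethoxy-6-methyl-2-oxocyclohex-3-en-1-yl]methyl}trimethylammonium iodide | O=C1C=C(OCC)C[C@H](C)C1C[N+](C)(C)C.[I-] | intermediate
12 | (5S)-3-ethoxy-5-methyl-6-methylidenecyclohex-2-en-1-one | C=C1C(=O)C=C(OCC)C[C@@H]1C | intermediate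
13 | 2-[(trimethylsilyl)methyl]prop-2-en-1-yl acetate | CC(=O)OCC(=C)C[Si](C)(C)C | starting material
14 | (5R,10S)-8-ethoxy-10-methyl-2-methylidenespiro[4.5]dec-7-en-6-one | C=C1C[C@@]2(CC1)C(=O)C=C(OCC)C[C@@H]2C | intermediate
15 | tributyl(iodomethyl)stannane | CCCC[Sn](CCCC)(CCCC)CI | starting material
16 | (4-methoxyphenyl)methanol | COc1ccc(CO)cc1 | starting material
17 | tributyl{[(4-methoxyphenyl)methoxy]methyl}stannane | CCCC[Sn](CCCC)(CCCC)COCc1ccc(OC)cc1 | intermediate
18 | (5R,10S)-8-ethoxy-6-{[(4-methoxyphenyl)methoxy]methyl}-10-methyl-2-methylidenespiro[4.5]dec-7-en-6-ol (C6 epimers, formed as lithium alkoxide) | C=C1C[C@@]2(CC1)C(O)(COCc1ccc(OC)cc1)C=C(OCC)C[C@@H]2C | intermediate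
19 | (5R,10S)-6-{[(4-methoxyphenyl)methoxy]methyl}-10-methyl-2-methylidenespiro[4.5]dec-6-en-8-one | C=C1C[C@@]2(CC1)C(COCc1ccc(OC)cc1)=CC(=O)C[C@@H]2C | intermediate
20 | (5R,9S,10R)-9-hydroxy-6-{[(4-methoxyphenyl)methoxy]methyl}-10-methyl-2-methylidenespiro[4.5]dec-6-en-8-one | C=C1C[C@@]2(CC1)C(COCc1ccc(OC)cc1)=CC(=O)[C@@H](O)[C@@H]2C | intermediate
21 | (5R,8S,9S,10R)-6-{[(4-methoxyphenyl)methoxy]methyl}-10-methyl-2-methylidenespiro[4.5]dec-6-ene-8,9-diol | C=C1C[C@@]2(CC1)C(COCc1ccc(OC)cc1)=C[C@H](O)[C@@H](O)[C@@H]2C | intermediate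
22 | (5R,8S,9S,10R)-8,9-bis[(tert-butyldimethylsilyl)oxy]-6-{[(4-methoxyphenyl)methoxy]methyl}-10-methyl-2-methylidenespiro[4.5]dec-6-ene | C=C1C[C@@]2(CC1)C(COCc1ccc(OC)cc1)=C[C@H](O[Si](C)(C)C(C)(C)C)[C@@H](O[Si](C)(C)C(C)(C)C)[C@@H]2C | intermediate
23 | (5R,8S,9S,10R)-8,9-bis[(tert-butyldimethylsilyl)oxy]-2-(hydroxymethyl)-6-{[(4-methoxyphenyl)methoxy]methyl}-10-methylspiro[4.5]dec-6-en-2-ol (C2 epimers) | OCC1(O)C[C@@]2(CC1)C(COCc1ccc(OC)cc1)=C[C@H](O[Si](C)(C)C(C)(C)C)[C@@H](O[Si](C)(C)C(C)(C)C)[C@@H]2C | intermediate
24 | (5R,8S,9S,10R)-8,9-bis[(tert-butyldimethylsilyl)oxy]-6-{[(4-methoxyphenyl)methoxy]methyl}-10-methylspiro[4.5]dec-6-en-2-one | O=C1C[C@@]2(CC1)C(COCc1ccc(OC)cc1)=C[C@H](O[Si](C)(C)C(C)(C)C)[C@@H](O[Si](C)(C)C(C)(C)C)[C@@H]2C | intermediate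
25 | (2R)-N-[(5R,8S,9S,10R)-8,9-bis[(tert-butyldimethylsilyl)oxy]-6-{[(4-methoxyphenyl)methoxy]methyl}-10-methylspiro[4.5]dec-6-en-2-ylidene]-2-(methoxymethyl)pyrrolidin-1-amine | COC[C@H]1CCCN1N=C1C[C@@]2(CC1)C(COCc1ccc(OC)cc1)=C[C@H](O[Si](C)(C)C(C)(C)C)[C@@H](O[Si](C)(C)C(C)(C)C)[C@@H]2C | intermediate
26 | tert-butyl 2-bromoacetate | CC(C)(C)OC(=O)CBr | starting material
27 | tert-butyl 2-[(2R,5R,8S,9S,10R)-8,9-bis[(tert-butyldimethylsilyl)oxy]-3-{[(2R)-2-(methoxymethyl)pyrrolidin-1-yl]imino}-6-{[(4-methoxyphenyl)methoxy]methyl}-10-methylspiro[4.5]dec-6-en-2-yl]acetate | COC[C@H]1CCCN1N=C1C[C@@]2(C[C@@H]1CC(=O)OC(C)(C)C)C(COCc1ccc(OC)cc1)=C[C@H](O[Si](C)(C)C(C)(C)C)[C@@H](O[Si](C)(C)C(C)(C)C)[C@@H]2C | intermediate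
28 | tert-butyl 2-[(2R,5R,8S,9S,10R)-8,9-bis[(tert-butyldimethylsilyl)oxy]-6-{[(4-methoxyphenyl)methoxy]methyl}-10-methyl-3-oxospiro[4.5]dec-6-en-2-yl]acetate | O=C1C[C@@]2(C[C@@H]1CC(=O)OC(C)(C)C)C(COCc1ccc(OC)cc1)=C[C@H](O[Si](C)(C)C(C)(C)C)[C@@H](O[Si](C)(C)C(C)(C)C)[C@@H]2C | intermediate
29 | tert-butyl 2-[(2R,3R,5R,8S,9S,10R)-8,9-bis[(tert-butyldimethylsilyl)oxy]-3-hydroxy-6-{[(4-methoxyphenyl)methoxy]methyl}-10-methylspiro[4.5]dec-6-en-2-yl]acetate (formed as lithium alkoxide) | O[C@@H]1C[C@@]2(C[C@@H]1CC(=O)OC(C)(C)C)C(COCc1ccc(OC)cc1)=C[C@H](O[Si](C)(C)C(C)(C)C)[C@@H](O[Si](C)(C)C(C)(C)C)[C@@H]2C | intermediate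
30 | (1R,3a'R,4S,5S,6R,6a'R)-4,5-bis[(tert-butyldimethylsilyl)oxy]-2-{[(4-methoxyphenyl)methoxy]methyl}-6-methyl-3a',4',6',6a'-tetrahydrospiro[cyclohex-2-ene-1,5'-cyclopenta[b]furan]-2'(3'H)-one | O=C1O[C@@H]2C[C@@]3(C[C@@H]2C1)C(COCc1ccc(OC)cc1)=C[C@H](O[Si](C)(C)C(C)(C)C)[C@@H](O[Si](C)(C)C(C)(C)C)[C@@H]3C | intermediate
31 | 3'-[(dimethylamino)methyl] derivative of 30 (C3' epimers) | CN(C)CC1C(=O)O[C@@H]2C[C@@]3(C[C@H]12)C(COCc1ccc(OC)cc1)=C[C@H](O[Si](C)(C)C(C)(C)C)[C@@H](O[Si](C)(C)C(C)(C)C)[C@@H]3C | intermediate
32 | 3'-[(trimethylammonio)methyl] derivative of 30, iodide | C[N+](C)(C)CC1C(=O)O[C@@H]2C[C@@]3(C[C@H]12)C(COCc1ccc(OC)cc1)=C[C@H](O[Si](C)(C)C(C)(C)C)[C@@H](O[Si](C)(C)C(C)(C)C)[C@@H]3C.[I-] | intermediate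
33 | (1R,3a'R,4S,5S,6R,6a'R)-4,5-bis[(tert-butyldimethylsilyl)oxy]-2-{[(4-methoxyphenyl)methoxy]methyl}-6-methyl-3'-methylidene-3a',4',6',6a'-tetrahydrospiro[cyclohex-2-ene-1,5'-cyclopenta[b]furan]-2'(3'H)-one | C=C1C(=O)O[C@@H]2C[C@@]3(C[C@H]12)C(COCc1ccc(OC)cc1)=C[C@H](O[Si](C)(C)C(C)(C)C)[C@@H](O[Si](C)(C)C(C)(C)C)[C@@H]3C | intermediate
34 | (1R,3a'R,4S,5S,6R,6a'R)-4,5-bis[(tert-butyldimethylsilyl)oxy]-2-(hydroxymethyl)-6-methyl-3'-methylidene-3a',4',6',6a'-tetrahydrospiro[cyclohex-2-ene-1,5'-cyclopenta[b]furan]-2'(3'H)-one | C=C1C(=O)O[C@@H]2C[C@@]3(C[C@H]12)C(CO)=C[C@H](O[Si](C)(C)C(C)(C)C)[C@@H](O[Si](C)(C)C(C)(C)C)[C@@H]3C | intermediate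
35 | (Z)-2-methylbut-2-enoic acid (angelic acid) | C/C=C(/C)C(=O)O | starting material
36 | (Z)-2-methylbut-2-enoic 2,4,6-trichlorobenzoic anhydride | C/C=C(/C)C(=O)OC(=O)c1c(Cl)cc(Cl)cc1Cl | intermediate
37 | [(1R,3a'R,4S,5S,6R,6a'R)-4,5-bis[(tert-butyldimethylsilyl)oxy]-6-methyl-3'-methylidene-2'-oxo-3',3a',4',6a'-tetrahydro-2'H,6'H-spiro[cyclohex-2-ene-1,5'-cyclopenta[b]furan]-2-yl]methyl (2Z)-2-methylbut-2-enoate | C=C1C(=O)O[C@@H]2C[C@@]3(C[C@H]12)C(COC(=O)/C(C)=C\C)=C[C@H](O[Si](C)(C)C(C)(C)C)[C@@H](O[Si](C)(C)C(C)(C)C)[C@@H]3C | intermediate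
38 | [(1R,3a'R,4S,5S,6R,6a'R)-4,5-dihydroxy-6-methyl-3'-methylidene-2'-oxo-3',3a',4',6a'-tetrahydro-2'H,6'H-spiro[cyclohex-2-ene-1,5'-cyclopenta[b]furan]-2-yl]methyl (2Z)-2-methylbut-2-enoate | C=C1C(=O)O[C@@H]2C[C@@]3(C[C@H]12)C(COC(=O)/C(C)=C\C)=C[C@H](O)[C@@H](O)[C@@H]3C | target

## Step count and least certain steps

Total: 18 steps. Longest linear sequence: 17 steps (steps 1–5 and 7–18); step 6 is a one-step side branch that makes stannane 17.

Step 5 (key step). The most likely failures are loss of 12 by dimerisation or by double-bond migration towards a phenol before it is captured, slow Michael addition because the vinylogous ester lowers the electrophilicity of the methylene ketone, protonation of the intermediate enolate before ring closure, and incomplete face control at C5. The fallback makes the same two bonds in two separate steps. It sets out from 12: a Hosomi–Sakurai conjugate allylation with 2-(chloromethyl)allyltrimethylsilane (TiCl4, CH2Cl2, −78 °C) forms C6–C7 and gives (5S)-6-[3-(chloromethyl)but-3-en-1-yl]-3-ethoxy-5-methylcyclohex-2-en-1-one F1. KOt-Bu in THF at 0 °C then closes C5–C9 by intramolecular enolate alkylation anti to C15, and the route is rejoined at 14.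

Step 3. The exchange may stall at an equilibrium because the thiolate can add back, or the thiolate may add to the product. The fallback sets out from 8, which is oxidised with m-CPBA (CH2Cl2, −78 °C) to (5R)-5-methyl-3-(phenylsulfinyl)cyclohex-2-en-1-one F2. Its sulfinyl group is a much better leaving group and does not re-add, so NaOEt in EtOH at 0 °C should give 9, where the route is rejoined.

Step 9. Internal hydride delivery through a five-membered transition state may be too slow, so that external attack gives a mixture at C2, or the acidic medium may ionise the allylic carbinol. The fallback replaces internal delivery by conformational control. It sets out from 20, whose O3 is silylated (t-BuMe2SiOTf, 2,6-lutidine) to (5R,9S,10R)-9-[(tert-butyldimethylsilyl)oxy]-6-{[(4-methoxyphenyl)methoxy]methyl}-10-methyl-2-methylidenespiro[4.5]dec-6-en-8-one F3. Luche reduction (NaBH4, CeCl3·7H2O, MeOH, −78 °C) should add hydride axially to the half-chair with O3 and C15 equatorial and give (5R,8S,9S,10R)-9-[(tert-butyldimethylsilyl)oxy]-6-{[(4-methoxyphenyl)methoxy]methyl}-10-methyl-2-methylidenespiro[4.5]dec-6-en-8-ol F4. A second silylation rejoins the route at 22.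

Step 13. Deprotonation may not be fully selective for C7 over C9, hydrazone formation or hydrolysis may be slow at the hindered ketone, the substrate may oppose the auxiliary, and the silyl ethers may suffer during the oxalic acid hydrolysis. The fallback drops the auxiliary and uses the fact that C7 is epimerisable. It sets out from 24: the lithium enolate (LiN(i-Pr)2, THF, −78 °C) is alkylated with 26 in the presence of DMPU to give 28 together with its C7 epimer tert-butyl 2-[(2S,5R,8S,9S,10R)-8,9-bis[(tert-butyldimethylsilyl)oxy]-6-{[(4-methoxyphenyl)methoxy]methyl}-10-methyl-3-oxospiro[4.5]dec-6-en-2-yl]acetate F5. After separation, F5 is re-equilibrated with DBU and recycled, and the route is rejoined at 28.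

Step 17. The angeloyl unit may isomerise from Z to E through reversible conjugate addition of amine or carboxylate to the activated acyl species, acylation may be slow, and nucleophiles may add to the methylene lactone. The fallback activates the alcohol and not the acid. It sets out from 34, which is converted by an Appel reaction (CBr4, PPh3, CH2Cl2, 0 °C) into (1R,3a'R,4S,5S,6R,6a'R)-2-(bromomethyl)-4,5-bis[(tert-butyldimethylsilyl)oxy]-6-methyl-3'-methylidene-3a',4',6',6a'-tetrahydrospiro[cyclohex-2-ene-1,5'-cyclopenta[b]furan]-2'(3'H)-one F6. O-alkylation of the caesium salt of 35 (Cs2CO3, DMF, rt) is an SN2 process in which the acid is never an acyl electrophile, and it rejoins the route at 37.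

## Further compounds

F1 | step 5 | (5S)-6-[3-(chloromethyl)but-3-en-1-yl]-3-ethoxy-5-methylcyclohex-2-en-1-one (C6 epimers) | ClCC(=C)CCC1C(=O)C=C(OCC)C[C@@H]1C
F2 | step 3 | (5R)-5-methyl-3-(phenylsulfinyl)cyclohex-2-en-1-one (sulfur epimers) | O=C1C=C(S(=O)c2ccccc2)C[C@H](C)C1
F3 | step 9 | (5R,9S,10R)-9-[(tert-butyldimethylsilyl)oxy]-6-{[(4-methoxyphenyl)methoxy]methyl}-10-methyl-2-methylidenespiro[4.5]dec-6-en-8-one | C=C1C[C@@]2(CC1)C(COCc1ccc(OC)cc1)=CC(=O)[C@@H](O[Si](C)(C)C(C)(C)C)[C@@H]2C
F4 | step 9 | (5R,8S,9S,10R)-9-[(tert-butyldimethylsilyl)oxy]-6-{[(4-methoxyphenyl)methoxy]methyl}-10-methyl-2-methylidenespiro[4.5]dec-6-en-8-ol | C=C1C[C@@]2(CC1)C(COCc1ccc(OC)cc1)=C[C@H](O)[C@@H](O[Si](C)(C)C(C)(C)C)[C@@H]2C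
F5 | step 13 | tert-butyl 2-[(2S,5R,8S,9S,10R)-8,9-bis[(tert-butyldimethylsilyl)oxy]-6-{[(4-methoxyphenyl)methoxy]methyl}-10-methyl-3-oxospiro[4.5]dec-6-en-2-yl]acetate | O=C1C[C@@]2(C[C@H]1CC(=O)OC(C)(C)C)C(COCc1ccc(OC)cc1)=C[C@H](O[Si](C)(C)C(C)(C)C)[C@@H](O[Si](C)(C)C(C)(C)C)[C@@H]2C
F6 | step 17 | (1R,3a'R,4S,5S,6R,6a'R)-2-(bromomethyl)-4,5-bis[(tert-butyldimethylsilyl)oxy]-6-methyl-3'-methylidene-3a',4',6',6a'-tetrahydrospiro[cyclohex-2-ene-1,5'-cyclopenta[b]furan]-2'(3'H)-one | C=C1C(=O)O[C@@H]2C[C@@]3(C[C@H]12)C(CBr)=C[C@H](O[Si](C)(C)C(C)(C)C)[C@@H](O[Si](C)(C)C(C)(C)C)[C@@H]3C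
A1 | alternative 1 | cyclopropane-fused spiro lactone (C6–C7–C11 three-membered ring, C3 silyl ether, C14 methyl) | O=C1O[C@@H]2C[C@@]3([C@@H]4[C@H]1[C@H]24)C(C)=CC[C@@H](O[Si](C)(C)C(C)(C)C)[C@@H]3C
A2 | alternative 1 | 9-[(tert-butyldimethylsilyl)oxy]-6,10-dimethylspiro[4.5]deca-3,6-dien-2-yl 2-diazoacetate (configured as the target at C3, C4, C5 and C8) | [N-]=[N+]=CC(=O)O[C@@H]1C[C@@]2(C=C1)C(C)=CC[C@@H](O[Si](C)(C)C(C)(C)C)[C@@H]2C
A3 | alternative 2 | (5R,8S,9S,10R)-8,9-bis[(tert-butyldimethylsilyl)oxy]-6-{[(4-methoxyphenyl)methoxy]methyl}-10-methylspiro[4.5]dec-6-en-2-one | O=C1C[C@@]2(CC1)C(COCc1ccc(OC)cc1)=C[C@H](O[Si](C)(C)C(C)(C)C)[C@@H](O[Si](C)(C)C(C)(C)C)[C@@H]2C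
A4 | alternative 2 | 3-[(5Z)-3,4-bis[(tert-butyldimethylsilyl)oxy]-6-iodo-7-[(4-methoxyphenyl)methoxy]hept-5-en-2-yl]cyclopent-2-en-1-one (configured as the target at C2, C3 and C4) | O=C1C=C(CC1)[C@@H](C)[C@H](O[Si](C)(C)C(C)(C)C)[C@@H](O[Si](C)(C)C(C)(C)C)/C=C(\I)COCc1ccc(OC)cc1
A5 | alternative 3 | methyl 2-(9-acetoxy-6-hydroxy-6,10-dimethyl-2-oxospiro[4.5]dec-3-en-3-yl)acetate | O=C1C[C@@]2(C=C1CC(=O)OC)[C@@](C)(O)CC[C@@H](OC(C)=O)[C@@H]2C
A6 | alternative 3 | methyl 2-(6-acetoxy-5,8a-dimethyl-3-oxo-3,5,6,7,8,8a-hexahydronaphthalen-2-yl)acetate (angular methyl trans to the C5 methyl) | COC(=O)CC1=C[C@]2(C)CC[C@@H](OC(C)=O)[C@H](C)C2=CC1=O
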